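Before you trust a share, ask when it was read.

| flask | starting material | other conformer | free catalyst | temperature | remark | time |
|---|---|---|---|---|---|---|
| Wednesday's | 20 mM | 10 mM | 10 µM | 40 °C | run made earlier |  |
| Friday's | 20 mM | 10 mM | 15 µM | 62 °C | run made earlier |  |
| zeta | 20 mM | 10.0 mM | 20 µM | 50 °C |  | 2.5 h |
| epsilon | 20 mM | 10.0 mM | 20 µM | 30 °C |  | 2.5 h |
| gamma | 20 mM | 10.0 mM | 20 µM | 70 °C |  | 2.5 h |

Wednesday's run (percent of the starting material and other conformer together charged)

| time / h | target / % | isomer of the product / % |
|---|---|---|
| 0.200 | 1.6 | 0 |
| 0.417 | 1.3 | 0 |
| 0.667 | 1.9 | 0 |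
| 1.33 | 4.2 | 0 |
| 2.50 | 9.3 | 2.5 |

Friday's run (percent of the starting material and other conformer together charged)

| time / min | target / % | isomer of the product / % |
|---|---|---|
| 12.0 | 4.8 | 2.5 |
| 20.0 | 5.9 | 2.6 |
| 30.0 | 11.0 | 3.0 |
| 40.0 | 13.5 | 4.7 |
| 50.0 | 16.5 | 5.2 |

(scatter of a reading: 1 percentage point)

- the earlier runs were read with a standard deviation of 1 percentage point
- in a conversion other conformer counts as not yet reacted

1. the best flask by share of target in all that became target or isomer of the product; "all alike" if 1.5 percentage points covers them all (zeta / epsilon / gamma / all alike)
2. share of target in all that became target or isomer of the product, zeta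
3. share of target in all that became target or isomer of the product, epsilon
4. share of target in all that became target or isomer of the product, gamma

Wednesday's last reading, at 2.50 h, shows 2.5 % of isomer of the product beside 9.3 % of target, and Friday's, at 50.0 min, shows 5.2 % beside 16.5 %. Suppose the catalyst makes target from starting material and isomer from other conformer. The catalyst then cancels from the ratio of the two products, so I divide that ratio by [other conformer]/[starting material] as charged. This gives 0.538 on Wednesday's run and 0.630 on Friday's. Zeta's temperature lies between theirs, so I take the mean of the two as the isomer factor, a selectivity factor, 0.584. For zeta I reckon a share of 77.4 %.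

But the charged ratio is a start value. On Friday's run, the last readings put target at 24.8 % of the starting material charged and isomer at 15.6 % of the other conformer charged, so, as far as these readings go and if each product comes from its own charge, [other conformer]/[starting material] has climbed in Friday's run.

The forecast names epsilon, with 77 % for zeta, 80 % for epsilon and 74 % for gamma: “Selectivity therefore falls gently with temperature”. I differ on gamma, which runs hotter than Friday's, with more catalyst and for longer, so I expect its share below the forecast's.

The flasks give 77.2 % for zeta, 84.5 % for epsilon and 64.8 % for gamma, so epsilon is best.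

    starting material + free catalyst → free catalyst + target (k = 2500 /M/min, Ea = 49.0 kJ/mol)
    free catalyst → spent catalyst (k = 0.0140 /min, Ea = 95.0 kJ/mol)
    starting material ⇌ other conformer (K = 1.50, k = 0.0130 /min, Ea = 101 kJ/mol, ΔH = −43.0 kJ/mol)
    2 free catalyst ⇌ resting dimer, settled at all times (K = 2.20 × 10⁵ /M, ΔH = −40.0 kJ/mol)
    free catalyst + other conformer → free catalyst + isomer of the product (k = 1200 /M/min, Ea = 56.0 kJ/mol)
    (constants at 70 °C)

Read at 2.50 h, zeta's isomer factor is 0.591, but gamma's is 1.09. Gamma then holds 18.5 % of other conformer beside 10.1 % of starting material, a ratio of 1.83 against 0.500 charged. Take zeta's neighbour with 8.0 mM of starting material: the isomer factor on its charged ratio gives 57.8 %, and at 2.50 h that flask gives 60.4 %.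

The data were computed from invented constants.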